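No rate constant is given, so I start from the one constant the two runs share, the gas held at 0.78 mM.

| flask | substrate | gas | remark | time |
|---|---|---|---|---|
| Friday's | 10 mM | 0.78 mM (held) | the very flask that is asked about, followed so far |  |
| Tuesday's | 5 mM | 0.78 mM (held) | run made earlier |  |
| flask | 10 mM | 0.78 mM (held) |  | 20 h |

| run | time / h | product / % | substrate / % |
|---|---|---|---|
| Friday's | 0.200 | 0.4 | 99.5 |
| Friday's | 0.667 | 2.1 | 98.2 |
| Friday's | 1.00 | 2.8 | 96.4 |
| Friday's | 1.50 | 5.7 | 94.9 |
| Friday's | 2.50 | 9.3 | 91.1 |
| Tuesday's | 1.50 | 8.6 | 91.3 |
| Tuesday's | 3.00 | 19.4 | 80.7 |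
| Tuesday's | 5.00 | 32.4 | 68.3 |
| Tuesday's | 6.00 | 37.8 | 61.9 |
| Tuesday's | 8.00 | 49.0 | 51.4 |

(scatter of a reading: 0.3 percentage points)

- at the start none of the gas is in solution

* the product in the flask at 20 h, as a percentage of the substrate charged
* the substrate in the flask at 20 h, as a percentage of the substrate charged
* concentration of by-product at 20 h, in mM

Friday's run, with 10 mM of substrate, makes product at 0.372 mM h⁻¹ on average up to 2.50 h. Tuesday's run, with 5 mM, makes 0.306 mM h⁻¹ up to 8.00 h. Twice the substrate gives a rate 1.22 times as high, less than the doubling, so I suspect a supply from the gas as the rate-limiting step. I take Tuesday's rate because it covers the longer stretch. Two times then matter for the asked flask: the 20 h it runs, and the turnover time, the charge divided by the supply rate, 32.7 h. Their ratio gives me 61.2% product. The readings show no by-product, so I give no figure for it.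

The forecast says 66% product, 33.5% substrate and 0.05 mM by-product, holding that “the rate is nearly saturated in substrate”.

The flask gives 63.7% product, 36.3% substrate and 1.82 mM by-product.

    substrate + reagent ⇌ product + by-product (K = 15.0, k = 946 L mol⁻¹ h⁻¹)
    gas ⇌ reagent, rate k2*(csat - [reagent]) (kL = 0.513 h⁻¹)
    crystals ⇌ by-product, rate k3*(cs3 - [by-product]) while solid is left; crystals form when [by-product] > cs3 (solubility = 1.80 mM, k = 11.9 h⁻¹)

At 20.0 h the reagent's half-life by the forward step alone is 0.20 h, shorter than the 1.35 h of the gas passage, and c(reagent) stands at 0.281 mM. One by-product comes with each product, so my 6.12 mM of turnover faces 1.82 mM dissolved plus 4.55 mM as crystals. In the neighbour flask with 4.0 mM of substrate, the turnover time is 13.1 h, shorter than the 20 h, so my reckoning gives the whole charge turned over within that run. Computed, that neighbour flask holds 85.0% product and 15.0% substrate at 20 h, with c(reagent) at 0.712 mM, so substrate and reagent both remain there and the turnover time overstates its conversion.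

Readings and results stem from a simulated flask for substances that don't exist; scatter was added.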